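Read the scheme and the charges first, then the minutes of the meeting on this flask.

electrophile 0.075 M; nucleophile 0.150 M; free base 0.0600 M; protic impurity 1.50 mM; time 40 h

    electrophile + nucleophile → acid set free + target (k1 = 0.0019 L mol⁻¹ s⁻¹)
    nucleophile + acid set free ⇌ protonated nucleophile, settled at all times (K2 = 11000 L mol⁻¹)
    acid set free + free base ⇌ salt of the base, settled at all times (K3 = 6.7 × 10⁵ L mol⁻¹)
    electrophile + target → side product (k4 = 0.0049 L mol⁻¹ s⁻¹)
    crystals ⇌ target, rate k5*(cs5 - [target]) while solid is left; crystals form when [target] > cs5 (cs5 = 28 mM, k5 = 0.012 s⁻¹)
    nucleophile + protic impurity → quenched reagent (k6 = 0.17 L mol⁻¹ s⁻¹)

- why nothing more happens at 40 h, or that something still does (all of the electrophile has reacted / the nucleophile has run out first / it is still moving / the free base has run out first)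
- the target standing at 40 h, as a percentage of the electrophile charged
- the side product standing at 40 h, as a percentage of the electrophile charged

- percent here means electrophile units held: one side product counts as two
- what is said of target includes crystals
- crystals is a solid; its amount is given per volume of the solution
- the reaction counts as stopped when no species that holds the electrophile changes by six tenths of a point or more over the second half of the time
- run time (flask): 40 h

The first speaker, reckoning by hand, took the rate constant of the coupling over that of the side-product step, 0.388. She called it the ceiling ratio, the inverse of the selectivity factor: the dissolved target per nucleophile at which the side-product step removes target as fast as the coupling makes it. The ceiling is this ratio times the nucleophile. She noted that the electrophile half-life by the coupling, 0.68 h, is far shorter than the 40 h allowed, so she reckoned on full conversion of the electrophile in this flask.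

Dividing the two rates at fixed nucleophile and integrating, she obtained for f, the fraction of the ceiling reached at full conversion: f = 1 − exp(−(charge/ceiling + f)/2). She solved this by iteration. With nucleophile at its charge the ceiling was 58.2 mM, and f went from 0.5 to 0.591 to 0.610, so target came to 35.5 mM.

She then put that answer back. The coupling turnover is the mean of electrophile charge and target, which, after the impurity's share, gave a mean nucleophile of 0.121 M; she set protonation and crystals aside. The ceiling fell to 46.9 mM, f went to 0.669 and 0.678, and target to 31.8 mM. She committed to 42.4% target and 57.6% side product.

The second speaker gave the forecast: all of the electrophile has reacted, target 40%, side product 60%, on the ground that the target “competes strongly for the electrophile”. Her figures differ from those of the forecast.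

The flask ends thus: all of the electrophile has reacted, with target 40.1% and side product 59.9%. The side-product step is the main reason for the target's shortfall: struck out, target in this flask stands at >99.9% against 40.1%. With the nucleophile left at the end, this flask's ceiling is 35.1 mM, higher than the dissolved target, which stands at the solubility of 28 mM beside the crystals. For the neighbour charged with 0.045 M of electrophile, all else held, a mean nucleophile of 0.132 M gives a ceiling of 51.4 mM, f of 0.497 and target of 56.8%; the target of that neighbour stands at 54.9%.

Its constants were set for the occasion; the result is computed.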